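The top flavan unit is disconnected at O1–C8a and C2–C3: O1–C2 becomes the carbonyl of 3,4-bis(benzyloxy)benzaldehyde, and C3–C4–C4a–C8a an α-benzyloxy ketone on a 2-fluoro-4,6-bis(benzyloxy)phenyl ring. The key step exploits the place of C8a in ring A, ortho to C4a and meta to both ring-A oxygens: a C4 carbonyl turns C3 into an enol nucleophile and C8a–F into an SNAr site. A catalytic asymmetric syn-aldol sets C2 and C3, and the silyl aldolate closes ring C in the same flask. The derived flavan-4-ol serves twice, as C4 electrophile of the top unit and, after thiolysis, as middle unit; the mirror-image sequence gives the bottom unit.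

Key step: step 4

Remark: the units are called top (4β→8-linked), middle (carrying the 4-O-ether) and bottom (all-cis 3,4-diol unit), with flavan numbering (O1, C2, C3, C4, C4a, C5–C8, C8a); amide 5 is taken as a catalogue compound.
Remark: the (2R,3R)-tartrate-derived acyloxyborane is assumed to direct attack to the Re face of the aldehyde; if the first run shows the opposite sense, the ligand antipodes of steps 4 and 6 are exchanged.

Step 1
Reactants: 1 1,3,5-trifluorobenzene; 2 benzyl alcohol (2.05 equiv)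
Product: 4 1,3-bis(benzyloxy)-5-fluorobenzene, via 1-(benzyloxy)-3,5-difluorobenzene 3 (not isolated)
Conditions: NaH, DMF, 0 → 80 °C
Reagents that add atoms: none
Why: Twofold nucleophilic aromatic substitution (SNAr): each benzyloxy group that enters is meta to the remaining fluorines and so does not switch off the next displacement, while the third fluoride stays because only two equivalents of alkoxide are used.

Step 2
Reactants: 4 1,3-bis(benzyloxy)-5-fluorobenzene; 5 2-(benzyloxy)-N-methoxy-N-methylacetamide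
Product: 7 2-(benzyloxy)-1-[2,4-bis(benzyloxy)-6-fluorophenyl]ethan-1-one, via aryllithium 6 (not isolated)
Conditions: n-BuLi, THF, −78 °C; then 5, −78 → −20 °C; aq. NH4Cl
Reagents that add atoms: none
Why: Directed ortho-metalation followed by Weinreb ketone synthesis: the C–H flanked by fluorine and benzyloxy (two equivalent positions) is the most acidic and should be lithiated at −78 °C, where the ortho-fluoro aryllithium 6 does not lose LiF, and the chelated tetrahedral adduct of amide 5 prevents over-addition.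

Step 3
Reactants: 7 2-(benzyloxy)-1-[2,4-bis(benzyloxy)-6-fluorophenyl]ethan-1-one
Product: 8 (Z)-{[2-(benzyloxy)-1-[2,4-bis(benzyloxy)-6-fluorophenyl]ethenyl]oxy}trimethylsilane
Conditions: TMSOTf, Et3N, CH2Cl2, 0 °C
Reagents that add atoms: trimethylsilyl triflate (TMSOTf), C[Si](C)(C)OS(=O)(=O)C(F)(F)F
Why: Soft enolisation (silyl enol ether formation) at the only enolisable position should give the (Z)-enol silane, in which the aryl and benzyloxy groups are trans.

Step 4
Reactants: 8 (Z)-enol silane; 9 3,4-bis(benzyloxy)benzaldehyde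
Product: 11 (2R,3S)-3,5,7-tris(benzyloxy)-2-[3,4-bis(benzyloxy)phenyl]chroman-4-one (2,3-cis), via syn silyl aldolate 10 (not isolated)
Conditions: acyloxyborane from (2S,3S)-2-O-(2,6-diisopropoxybenzoyl)tartaric acid and BH3·THF (20 mol %), EtCN, −78 °C; then CsF (0.3 equiv), DMF, −40 → 0 °C
Reagents that add atoms: none
Why: The acyloxyborane activates aldehyde 9 and enol silane 8 adds through an open antiperiplanar transition state to give the syn silyl aldolate 10; fluoride then removes the silyl group, the alkoxide O1 displaces fluoride at C8a by addition–elimination, and the fluoride set free desilylates the next molecule. The closest known types are the Lewis acid-catalysed asymmetric Mukaiyama aldol of aryl ketone enol silanes with aromatic aldehydes and the fluoride-triggered intramolecular SNAr of an ortho-fluoroaryl ketone. Ring C closes in a 6-exo-trig mode through a Meisenheimer intermediate that the C4 carbonyl stabilises. C2 is set by the catalyst, whose antipode is chosen to expose the Si face of the aldehyde, and C3 is set relative to C2 by the syn preference of the open transition state; a syn aldol with O1 retained maps onto the 2,3-cis flavanone. The step needs chemoselective arylation of O1, secured because C8a–F is the only leaving group on ring A and only the six-membered closure is possible, and it needs C3 to keep its configuration next to the ketone, secured by the low basicity of a fluoride-catalytic desilylation at or below 0 °C.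

Step 5
Reactants: 11 (2R,3S)-flavanone
Product: 12 (2R,3R,4R)-3,5,7-tris(benzyloxy)-2-[3,4-bis(benzyloxy)phenyl]chroman-4-ol (all-cis)
Conditions: NaBH4, THF/EtOH, −40 → 0 °C
Reagents that add atoms: none
Why: Hydride reduction of the aryl ketone under Felkin–Anh control: hydride should enter anti to the axial C3 benzyloxy group and place the C4 hydroxyl cis to it (4R), the low temperature keeping the base-labile C3 centre intact; this C4 configuration is lost again in steps 8 and 9.

Step 6
Reactants: 8 (Z)-enol silane; 9 3,4-bis(benzyloxy)benzaldehyde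
Product: 14 (2S,3R)-3,5,7-tris(benzyloxy)-2-[3,4-bis(benzyloxy)phenyl]chroman-4-one (2,3-cis), via syn silyl aldolate 13 (not isolated)
Conditions: acyloxyborane from (2R,3R)-2-O-(2,6-diisopropoxybenzoyl)tartaric acid and BH3·THF (20 mol %), EtCN, −78 °C; then CsF (0.3 equiv), DMF, −40 → 0 °C
Reagents that add atoms: none
Why: Same asymmetric Mukaiyama aldol and fluoride-relayed SNAr closure as step 4; the enantiomeric catalyst should direct the enol silane to the Re face of the aldehyde, which sets C2 as S and, through the syn preference, C3 as R.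

Step 7
Reactants: 14 (2S,3R)-flavanone
Product: 15 (2S,3S,4S)-3,5,7-tris(benzyloxy)-2-[3,4-bis(benzyloxy)phenyl]chroman-4-ol (all-cis)
Conditions: NaBH4, THF/EtOH, −40 → 0 °C
Reagents that add atoms: none
Why: Felkin–Anh hydride reduction as in step 5, here stereodefining: attack anti to the axial C3 benzyloxy group should set C4 as S, cis to both neighbours, the configuration the bottom unit keeps to the end.

Step 8
Reactants: 12 (2R,3R,4R)-chroman-4-ol; 16 2,6-dimethylbenzenethiol (3 equiv)
Product: 17 (2R,3S,4S)-3,5,7-tris(benzyloxy)-2-[3,4-bis(benzyloxy)phenyl]-4-[(2,6-dimethylphenyl)sulfanyl]chromane (4β, 3,4-trans; the 3S label reflects only the priority of sulfur)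
Conditions: BF3·OEt2 (0.5 equiv), 4 Å MS, CH2Cl2, −78 → −30 °C
Reagents that add atoms: none
Why: Lewis acid-mediated SN1 substitution (thiolysis of a flavan-4-ol): BF3 ionises the C4 hydroxyl to the cation stabilised by the C5 and C7 oxygens, and the thiol, in excess and far more nucleophilic than ring A, should add anti to the C3 benzyloxy group to give the 4β sulfide, a leaving group that resists hard Lewis acids.

Step 9
Reactants: 12 (2R,3R,4R)-chroman-4-ol; 17 4β-sulfide (2.5 equiv, excess recovered)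
Product: 18 deca-O-benzyl dimer: (2R,3R,4R) top unit bonded from C4 (β) to C8 of the (2R,3S,4S) 4β-[(2,6-dimethylphenyl)sulfanyl] lower unit
Conditions: BF3·OEt2, 4 Å MS, CH2Cl2, −78 → −40 °C, slow addition of 12
Reagents that add atoms: none
Why: Friedel–Crafts alkylation through the C4 benzylic cation of 12: the hard Lewis acid ionises the C4 hydroxyl but leaves the C4 sulfide of 17 untouched, C8 of 17 (the most nucleophilic ring-A position) attacks anti to the C3 benzyloxy group and should set C4 of the top unit as R (4β→8), and the excess of 17 suppresses self-condensation of 12.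

Step 10
Reactants: 18 dimer sulfide; 15 (2S,3S,4S)-chroman-4-ol (2 equiv)
Product: 19 pentadeca-O-benzyl ether of the target: top (2R,3R,4R), middle (2R,3R,4S), bottom (2S,3S,4S), C4(middle)–O–C4(bottom)
Conditions: AgOTf, 2,6-di-tert-butyl-4-methylpyridine, 4 Å MS, CH2Cl2, −40 → 0 °C
Reagents that add atoms: none
Why: Thiophile-promoted SN1 etherification (the thioglycoside type of activation): AgOTf removes the arylthio group as silver thiolate, alcohol 15 adds through oxygen to the C4 cation anti to the C3 benzyloxy group and should set C4 of the middle unit as S, the hindered pyridine takes up the proton so that the ether forms under kinetic control and does not re-ionise to C-alkylate ring A, and C4 of 15 is retained because its C–O bond is not broken.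

Step 11
Reactants: 19 pentadeca-O-benzyl ether
Product: 20 CNP0310719.1
Conditions: H2 (1 atm), Pd(OH)2/C, THF/MeOH/H2O, rt
Reagents that add atoms: none
Why: Catalytic hydrogenolysis of the fifteen primary benzyl ethers under neutral conditions; the secondary, flanked C4–O–C4 ether and the ring C2–O1 bonds are benzylic too but should react far more slowly, so the reaction is stopped at the uptake of fifteen equivalents of hydrogen, and no stereocentre is affected.

Compound list
1 | 1,3,5-trifluorobenzene | Fc1cc(F)cc(F)c1 | starting material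
2 | benzyl alcohol | OCc1ccccc1 | starting material
3 | 1-(benzyloxy)-3,5-difluorobenzene (not isolated) | Fc1cc(F)cc(OCc2ccccc2)c1 | intermediate
4 | 1,3-bis(benzyloxy)-5-fluorobenzene | Fc1cc(OCc2ccccc2)cc(OCc2ccccc2)c1 | intermediate
5 | 2-(benzyloxy)-N-methoxy-N-methylacetamide | CON(C)C(=O)COCc1ccccc1 | starting material
6 | [2,4-bis(benzyloxy)-6-fluorophenyl]lithium (not isolated) | [Li]c1c(F)cc(OCc2ccccc2)cc1OCc1ccccc1 | intermediate
7 | 2-(benzyloxy)-1-[2,4-bis(benzyloxy)-6-fluorophenyl]ethan-1-one | O=C(COCc1ccccc1)c1c(F)cc(OCc2ccccc2)cc1OCc1ccccc1 | intermediate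
8 | (Z)-{[2-(benzyloxy)-1-[2,4-bis(benzyloxy)-6-fluorophenyl]ethenyl]oxy}trimethylsilane | C[Si](C)(C)O/C(=C\OCc1ccccc1)c1c(F)cc(OCc2ccccc2)cc1OCc1ccccc1 | intermediate
9 | 3,4-bis(benzyloxy)benzaldehyde | O=Cc1ccc(OCc2ccccc2)c(OCc2ccccc2)c1 | starting material
10 | (2S,3R)-2-(benzyloxy)-3-[3,4-bis(benzyloxy)phenyl]-1-[2,4-bis(benzyloxy)-6-fluorophenyl]-3-[(trimethylsilyl)oxy]propan-1-one (syn; not isolated) | C[Si](C)(C)O[C@H](c1ccc(OCc2ccccc2)c(OCc2ccccc2)c1)[C@H](OCc1ccccc1)C(=O)c1c(F)cc(OCc2ccccc2)cc1OCc1ccccc1 | intermediate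
11 | (2R,3S)-3,5,7-tris(benzyloxy)-2-[3,4-bis(benzyloxy)phenyl]chroman-4-one | c4ccccc4COc1cc(OCc4ccccc4)c2c(c1)O[C@H](c3ccc(OCc4ccccc4)c(OCc4ccccc4)c3)[C@H](OCc4ccccc4)C2=O | intermediate
12 | (2R,3R,4R)-3,5,7-tris(benzyloxy)-2-[3,4-bis(benzyloxy)phenyl]chroman-4-ol | c4ccccc4COc1cc(OCc4ccccc4)c2c(c1)O[C@H](c3ccc(OCc4ccccc4)c(OCc4ccccc4)c3)[C@H](OCc4ccccc4)[C@@H]2O | intermediate
13 | (2R,3S)-2-(benzyloxy)-3-[3,4-bis(benzyloxy)phenyl]-1-[2,4-bis(benzyloxy)-6-fluorophenyl]-3-[(trimethylsilyl)oxy]propan-1-one (syn, enantiomer of 10; not isolated) | C[Si](C)(C)O[C@@H](c1ccc(OCc2ccccc2)c(OCc2ccccc2)c1)[C@@H](OCc1ccccc1)C(=O)c1c(F)cc(OCc2ccccc2)cc1OCc1ccccc1 | intermediate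
14 | (2S,3R)-3,5,7-tris(benzyloxy)-2-[3,4-bis(benzyloxy)phenyl]chroman-4-one | c4ccccc4COc1cc(OCc4ccccc4)c2c(c1)O[C@@H](c3ccc(OCc4ccccc4)c(OCc4ccccc4)c3)[C@@H](OCc4ccccc4)C2=O | intermediate
15 | (2S,3S,4S)-3,5,7-tris(benzyloxy)-2-[3,4-bis(benzyloxy)phenyl]chroman-4-ol | c4ccccc4COc1cc(OCc4ccccc4)c2c(c1)O[C@@H](c3ccc(OCc4ccccc4)c(OCc4ccccc4)c3)[C@@H](OCc4ccccc4)[C@H]2O | intermediate
16 | 2,6-dimethylbenzenethiol | Cc1cccc(C)c1S | starting material
17 | (2R,3S,4S)-3,5,7-tris(benzyloxy)-2-[3,4-bis(benzyloxy)phenyl]-4-[(2,6-dimethylphenyl)sulfanyl]chromane | c4ccccc4COc1cc(OCc4ccccc4)c2c(c1)O[C@H](c3ccc(OCc4ccccc4)c(OCc4ccccc4)c3)[C@H](OCc4ccccc4)[C@H]2Sc5c(C)cccc5C | intermediate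
18 | deca-O-benzyl epicatechin-(4β→8)-4β-[(2,6-dimethylphenyl)sulfanyl]epicatechin | c4ccccc4COc1cc(OCc4ccccc4)c2c(c1)O[C@H](c3ccc(OCc4ccccc4)c(OCc4ccccc4)c3)[C@H](OCc4ccccc4)[C@H]2c1c(OCc4ccccc4)cc(OCc4ccccc4)c2c1O[C@H](c3ccc(OCc4ccccc4)c(OCc4ccccc4)c3)[C@H](OCc4ccccc4)[C@H]2Sc5c(C)cccc5C | intermediate
19 | pentadeca-O-benzyl ether of the target | c4ccccc4COc1cc(OCc4ccccc4)c2c(c1)O[C@H](c3ccc(OCc4ccccc4)c(OCc4ccccc4)c3)[C@H](OCc4ccccc4)[C@H]2c1c(OCc4ccccc4)cc(OCc4ccccc4)c2c1O[C@H](c3ccc(OCc4ccccc4)c(OCc4ccccc4)c3)[C@H](OCc4ccccc4)[C@H]2O[C@H]6c7c(OCc4ccccc4)cc(OCc4ccccc4)cc7O[C@@H](c3ccc(OCc4ccccc4)c(OCc4ccccc4)c3)[C@H]6OCc4ccccc4 | intermediate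
20 | CNP0310719.1 | Oc1cc(O)c2c(c1)O[C@H](c1ccc(O)c(O)c1)[C@H](O)[C@H]2c1c(O)cc(O)c2c1O[C@H](c1ccc(O)c(O)c1)[C@H](O)[C@H]2O[C@H]1c2c(O)cc(O)cc2O[C@@H](c2ccc(O)c(O)c2)[C@H]1O | target

Total step count: 11. Longest linear sequence: 9 steps (steps 1, 2, 3, 4, 5, 8, 9, 10, 11).

Steps most likely to fail

Step 4. What may go wrong: erosion of syn or facial selectivity in the open transition state, retro-aldol scrambling once the alkoxide is unmasked, or epimerisation at C3 of the flavanone. The fallback sets out from 7 and comes back at 12. Ketone 7 is converted with i-Pr2NEt and the antipode of diisopinocampheylboron triflate that exposes the Si face of the aldehyde into its (Z)-boron enolate, which adds to 9 through a closed chair transition state. Oxidative work-up gives (2S,3R)-2-(benzyloxy)-3-[3,4-bis(benzyloxy)phenyl]-1-[2,4-bis(benzyloxy)-6-fluorophenyl]-3-hydroxypropan-1-one F1. Hydroxyl-directed reduction with Me4NBH(OAc)3 in MeCN/AcOH at −30 °C gives the 1,3-anti diol (1R,2S,3R)-2-(benzyloxy)-3-[3,4-bis(benzyloxy)phenyl]-1-[2,4-bis(benzyloxy)-6-fluorophenyl]propane-1,3-diol F2, which can neither fragment nor enolise. KOt-Bu in DMF at 60 °C then closes ring C by SNAr of the C2 alkoxide on C8a–F (the C4 alkoxide cannot reach C8a) and gives 12. With the enantiomeric boron reagent the same three operations would lead through (2R,3S)-2-(benzyloxy)-3-[3,4-bis(benzyloxy)phenyl]-1-[2,4-bis(benzyloxy)-6-fluorophenyl]-3-hydroxypropan-1-one F3 and (1S,2R,3S)-2-(benzyloxy)-3-[3,4-bis(benzyloxy)phenyl]-1-[2,4-bis(benzyloxy)-6-fluorophenyl]propane-1,3-diol F4 to 15, in place of steps 6 and 7.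

Step 10. What may go wrong: capture of the C4 cation by ring A of 15 (C-alkylation) in place of its hindered hydroxyl, or loss of the cation by elimination while the slow capture by the secondary alcohol is awaited. The fallback sets out from 18 and 15 and comes back at 19. AgOTf and 2,6-di-tert-butyl-4-methylpyridine in CH2Cl2 with 2-ethoxyethanol in large excess convert 18 into deca-O-benzyl epicatechin-(4β→8)-4β-(2-ethoxyethoxy)epicatechin F5; the unhindered primary alcohol should capture the cation anti to the C3 benzyloxy group faster than any ring A can. Alcohol 15 is silylated (TMSCl, imidazole, DMF) to (2S,3R,4S)-3,5,7-tris(benzyloxy)-2-[3,4-bis(benzyloxy)phenyl]-4-[(trimethylsilyl)oxy]chromane F6. Catalytic TMSOTf in CH2Cl2 at −78 °C then exchanges the 2-ethoxyethoxy group of F5 for the oxygen of F6, driven by silyl transfer to 2-ethoxyethanol, and Et3N quenches the cold mixture before C-alkylation can follow; the product is 19.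

Step 11. What may go wrong: hydrogenolysis of the doubly benzylic C4–O–C4 ether in competition with debenzylation. The fallback sets out from 19 and comes back at 20: single-electron reductive debenzylation with lithium 4,4′-di-tert-butylbiphenylide in THF at −78 °C, in which electron transfer should go to the unsubstituted phenyl rings of the benzyl groups and not to the oxygen-rich flavan rings, followed by a cold quench with NH4Cl/AcOH; no compound outside the list is formed (F0).

Further compounds
F1 | step 4 | (2S,3R)-2-(benzyloxy)-3-[3,4-bis(benzyloxy)phenyl]-1-[2,4-bis(benzyloxy)-6-fluorophenyl]-3-hydroxypropan-1-one | O[C@H](c1ccc(OCc2ccccc2)c(OCc2ccccc2)c1)[C@H](OCc1ccccc1)C(=O)c1c(F)cc(OCc2ccccc2)cc1OCc1ccccc1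
F2 | step 4 | (1R,2S,3R)-2-(benzyloxy)-3-[3,4-bis(benzyloxy)phenyl]-1-[2,4-bis(benzyloxy)-6-fluorophenyl]propane-1,3-diol | O[C@H](c1ccc(OCc2ccccc2)c(OCc2ccccc2)c1)[C@H](OCc1ccccc1)[C@H](O)c1c(F)cc(OCc2ccccc2)cc1OCc1ccccc1
F3 | step 4 | (2R,3S)-2-(benzyloxy)-3-[3,4-bis(benzyloxy)phenyl]-1-[2,4-bis(benzyloxy)-6-fluorophenyl]-3-hydroxypropan-1-one | O[C@@H](c1ccc(OCc2ccccc2)c(OCc2ccccc2)c1)[C@@H](OCc1ccccc1)C(=O)c1c(F)cc(OCc2ccccc2)cc1OCc1ccccc1
F4 | step 4 | (1S,2R,3S)-2-(benzyloxy)-3-[3,4-bis(benzyloxy)phenyl]-1-[2,4-bis(benzyloxy)-6-fluorophenyl]propane-1,3-diol | O[C@@H](c1ccc(OCc2ccccc2)c(OCc2ccccc2)c1)[C@@H](OCc1ccccc1)[C@@H](O)c1c(F)cc(OCc2ccccc2)cc1OCc1ccccc1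
F5 | step 10 | deca-O-benzyl epicatechin-(4β→8)-4β-(2-ethoxyethoxy)epicatechin | c4ccccc4COc1cc(OCc4ccccc4)c2c(c1)O[C@H](c3ccc(OCc4ccccc4)c(OCc4ccccc4)c3)[C@H](OCc4ccccc4)[C@H]2c1c(OCc4ccccc4)cc(OCc4ccccc4)c2c1O[C@H](c3ccc(OCc4ccccc4)c(OCc4ccccc4)c3)[C@H](OCc4ccccc4)[C@H]2OCCOCC
F6 | step 10 | (2S,3R,4S)-3,5,7-tris(benzyloxy)-2-[3,4-bis(benzyloxy)phenyl]-4-[(trimethylsilyl)oxy]chromane | c4ccccc4COc1cc(OCc4ccccc4)c2c(c1)O[C@@H](c3ccc(OCc4ccccc4)c(OCc4ccccc4)c3)[C@@H](OCc4ccccc4)[C@H]2O[Si](C)(C)C
F0 | step 11 | none | none
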